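**Retrosynthetic overview**
- The veratrate is attached last but one; the 6,7-ene of the enone is introduced last by dehydrogenation of the C8 ketone. The C4 carbinol comes from a hydroxyl-directed reduction of a 4-ketone.
- The five-membered ring is opened at C3–C3a, the bond closed last in the presumed biosynthesis (farnesyl C10–C6). Because C3 carries the hydroxyl, it is closed with inverted polarity, as an aldol of a cycloheptane-1,4-dione onto the side-chain isopropyl ketone.
- The seven-membered ring comes from a six-membered ring by a cationic 1,2-shift into an exocyclic tertiary centre carrying the methyl group and the side chain (compare bisabolyl cation to cycloheptenyl cation). This shift creates the quaternary stereocentre.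
- The six-membered carbinol comes from 3-ethoxy-5-methylcyclohexenone and an alkenyllithium made from 3-methylbutan-2-one and 2,3-dibromopropene.
- Ring order: six (bought), then seven (ring expansion), then five (aldol).

Assumption: the sense of induction of the cobalt–salen catalyst in step 5 cannot be predicted with certainty, so a first run shows which ligand enantiomer furnishes 12, and that one is used; bicyclic compounds carry azulene numbering, and the C6 methyl centre (sp2 after step 9) is carried as both epimers.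

**Step 1**
Reactants: 1 5-methylcyclohexane-1,3-dione
Product: 2 3-ethoxy-5-methylcyclohex-2-en-1-one
Conditions: EtOH, p-TsOH (cat.), toluene, reflux, Dean–Stark
Reagents that add atoms: ethanol, CCO
Why: acid-catalysed O-alkylation of the enolised 1,3-dione (vinylogous ester formation) driven by azeotropic removal of water; the racemic methyl-bearing carbon becomes sp2 in step 9.

**Step 2**
Reactants: 3 3-methylbutan-2-one; 4 2,3-dibromoprop-1-ene
Product: 6 6-bromo-2-methylhept-6-en-3-one, via lithium enolate 5 (not isolated)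
Conditions: LiN(i-Pr)2, THF, −78 °C; then 4, DMPU, −78 → −20 °C
Reagents that add atoms: none
Why: kinetic deprotonation at the methyl group followed by SN2 enolate alkylation at the allylic bromide; the vinylic bromide does not react.

**Step 3**
Reactants: 6 6-bromo-2-methylhept-6-en-3-one
Product: 7 2-(3-bromobut-3-en-1-yl)-2-(propan-2-yl)-1,3-dioxolane
Conditions: HOCH2CH2OH, p-TsOH (cat.), toluene, reflux, Dean–Stark
Reagents that add atoms: ethane-1,2-diol, OCCO
Why: ketalisation masks the isopropyl ketone against t-BuLi and keeps the carbonyl oxygen from trapping the cationic centre or forming a lactol in step 5.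

**Step 4**
Reactants: 7 2-(3-bromobut-3-en-1-yl)-2-(propan-2-yl)-1,3-dioxolane; 2 3-ethoxy-5-methylcyclohex-2-en-1-one
Product: 10 3-ethoxy-5-methyl-1-{4-[2-(propan-2-yl)-1,3-dioxolan-2-yl]but-1-en-2-yl}cyclohex-2-en-1-ol, via vinyllithium 8 (not isolated), via lithium alkoxide 9 (not isolated)
Conditions: t-BuLi (2.0 equiv), Et2O, −78 °C; then 2, THF, −78 → −20 °C; H2O quench, work-up at pH ≥ 8, used without chromatography
Reagents that add atoms: none
Why: bromine–lithium exchange and 1,2-addition of the alkenyllithium to the vinylogous ester carbonyl (first half of a Stork–Danheiser sequence); the carbinol is a vinylogous hemiketal and is kept acid-free, and the stereocentres present here are erased later.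

**Step 5**
Reactants: 10 3-ethoxy-5-methyl-1-{4-[2-(propan-2-yl)-1,3-dioxolan-2-yl]but-1-en-2-yl}cyclohex-2-en-1-ol
Product: 12 (2S,6RS)-2,6-dimethyl-2-(4-methyl-3-oxopentyl)cycloheptane-1,4-dione, via ring-expanded enol ether 11 (not isolated)
Conditions: trans-N,N′-bis(3,5-di-tert-butylsalicylidene)cyclohexane-1,2-diaminocobalt (C36H52CoN2O2, divalent cobalt, 5 mol%; enantiomer chosen for the 2S configuration of 12), 1-fluoro-2,4,6-trimethylpyridinium tetrafluoroborate (1.5 equiv), PhSiH3 (1.2 equiv), acetone, −20 → 0 °C; then 1 M HCl, THF, 23 °C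
Reagents that add atoms: water, O
Why: Proposed new method: Markovnikov hydrogen-atom transfer from a trivalent cobalt hydride to the 1,1-disubstituted alkene gives the tertiary radical, which the chiral cobalt–salen captures as a tetravalent alkylcobalt (radical–polar crossover); the electron-rich alkoxyvinyl carbon, a far better migrating group than the ring CH2, then shifts from the carbinol carbon to this centre with inversion (vinylogous semipinacol rearrangement, six to seven ring expansion) and loss of the hydroxyl proton gives the ketone, so the quaternary methyl stereocentre (2S) is set by the ligand in the displacement, and the acidic work-up hydrolyses enol ether and dioxolane; closest known reaction types are cobalt–salen hydrogen-atom-transfer semipinacol rearrangements of tertiary allylic alcohols and enantioselective cobalt–salen radical–polar crossover hydroalkoxylations.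

**Step 6**
Reactants: 12 (2S,6RS)-2,6-dimethyl-2-(4-methyl-3-oxopentyl)cycloheptane-1,4-dione
Product: 13 (3R,3aR,6RS,8aS)-3-hydroxy-6,8a-dimethyl-3-(propan-2-yl)hexahydroazulene-4,8(1H,5H)-dione
Conditions: KOt-Bu (0.2 equiv), t-BuOH/THF, 0 → 23 °C; AcOH quench
Reagents that add atoms: none
Why: reversible intramolecular aldol addition (5-enolexo) of the C3 enolate of the ring C4 ketone onto the isopropyl ketone; retro-aldol and enolisation at the ring-fusion carbon should funnel the ketols to the expected (not proven) thermodynamic isomer, trans-fused with the hydroxyl cis to, and hydrogen-bonded with, the C4 carbonyl and the isopropyl group anti to that ring carbon, while the other aldol modes give bridged or more congested ketols.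

**Step 7**
Reactants: 13 (3R,3aR,6RS,8aS)-3-hydroxy-6,8a-dimethyl-3-(propan-2-yl)hexahydroazulene-4,8(1H,5H)-dione
Product: 14 (3R,3aS,4S,6RS,8aS)-3,4-dihydroxy-6,8a-dimethyl-3-(propan-2-yl)octahydroazulen-8(1H)-one
Conditions: Me4NBH(OAc)3, MeCN/AcOH (1:1), −20 °C
Reagents that add atoms: none
Why: Evans–Saksena reduction: the acetoxyborohydride bound to the tertiary 3-hydroxyl delivers hydride to the C4 ketone on the face of that hydroxyl, giving the 1,3-anti diol (4S, hydroxyl cis to H-3a); the hindered, undirected C8 ketone is not reduced.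

**Step 8**
Reactants: 14 (3R,3aS,4S,6RS,8aS)-3,4-dihydroxy-6,8a-dimethyl-3-(propan-2-yl)octahydroazulen-8(1H)-one; 15 3,4-dimethoxybenzoyl chloride
Product: 16 (3R,3aS,4S,6RS,8aS)-3-hydroxy-6,8a-dimethyl-8-oxo-3-(propan-2-yl)decahydroazulen-4-yl 3,4-dimethoxybenzoate
Conditions: Et3N, DMAP (cat.), CH2Cl2, 0 → 23 °C
Reagents that add atoms: none
Why: DMAP-catalysed acylation of the secondary alcohol; the tertiary alcohol does not react under these conditions.

**Step 9**
Reactants: 16 (3R,3aS,4S,6RS,8aS)-3-hydroxy-6,8a-dimethyl-8-oxo-3-(propan-2-yl)decahydroazulen-4-yl 3,4-dimethoxybenzoate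
Product: 17 (3R,3aS,4S,8aS)-3-hydroxy-6,8a-dimethyl-8-oxo-3-(propan-2-yl)-1,2,3,3a,4,5,8,8a-octahydroazulen-4-yl 3,4-dimethoxybenzoate
Conditions: IBX (1.5 equiv), DMSO/toluene (1:2), 70 °C
Reagents that add atoms: none
Why: IBX dehydrogenation of a ketone to the enone; the C8 ketone can enolise only towards C7 because C8a is quaternary, so the 6-methyl-6,7-ene forms and both C6 epimers converge on the target.

**Compound list**
1 | 5-methylcyclohexane-1,3-dione | CC1CC(=O)CC(=O)C1 | starting material
2 | 3-ethoxy-5-methylcyclohex-2-en-1-one (racemic) | CCOC1=CC(=O)CC(C)C1 | intermediate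
3 | 3-methylbutan-2-one | CC(C)C(C)=O | starting material
4 | 2,3-dibromoprop-1-ene | C=C(Br)CBr | starting material
5 | lithium 3-methylbut-1-en-2-olate | [Li]OC(=C)C(C)C | intermediate
6 | 6-bromo-2-methylhept-6-en-3-one | CC(C)C(=O)CCC(Br)=C | intermediate
7 | 2-(3-bromobut-3-en-1-yl)-2-(propan-2-yl)-1,3-dioxolane | C=C(Br)CCC1(C(C)C)OCCO1 | intermediate
8 | {4-[2-(propan-2-yl)-1,3-dioxolan-2-yl]but-1-en-2-yl}lithium | [Li]C(=C)CCC1(C(C)C)OCCO1 | intermediate
9 | lithium alkoxide of 10 | [Li]OC1(C(=C)CCC2(C(C)C)OCCO2)C=C(OCC)CC(C)C1 | intermediate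
10 | 3-ethoxy-5-methyl-1-{4-[2-(propan-2-yl)-1,3-dioxolan-2-yl]but-1-en-2-yl}cyclohex-2-en-1-ol (racemic, both diastereomers) | OC1(C(=C)CCC2(C(C)C)OCCO2)C=C(OCC)CC(C)C1 | intermediate
11 | (2S,6RS)-4-ethoxy-2,6-dimethyl-2-{2-[2-(propan-2-yl)-1,3-dioxolan-2-yl]ethyl}cyclohept-3-en-1-one | O=C1CC(C)CC(OCC)=C[C@]1(C)CCC2(C(C)C)OCCO2 | intermediate
12 | (2S,6RS)-2,6-dimethyl-2-(4-methyl-3-oxopentyl)cycloheptane-1,4-dione | O=C1CC(C)CC(=O)C[C@]1(C)CCC(=O)C(C)C | intermediate
13 | (3R,3aR,6RS,8aS)-3-hydroxy-6,8a-dimethyl-3-(propan-2-yl)hexahydroazulene-4,8(1H,5H)-dione (trans-fused; 3-OH cis to 8a-CH3) | O=C1CC(C)CC(=O)[C@@]2(C)CC[C@@](O)(C(C)C)[C@H]12 | intermediate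
14 | (3R,3aS,4S,6RS,8aS)-3,4-dihydroxy-6,8a-dimethyl-3-(propan-2-yl)octahydroazulen-8(1H)-one | O[C@H]1CC(C)CC(=O)[C@@]2(C)CC[C@@](O)(C(C)C)[C@H]12 | intermediate
15 | 3,4-dimethoxybenzoyl chloride | COc1ccc(C(Cl)=O)cc1OC | starting material
16 | (3R,3aS,4S,6RS,8aS)-3-hydroxy-6,8a-dimethyl-8-oxo-3-(propan-2-yl)decahydroazulen-4-yl 3,4-dimethoxybenzoate | COc1ccc(C(=O)O[C@H]2CC(C)CC(=O)[C@@]3(C)CC[C@@](O)(C(C)C)[C@H]23)cc1OC | intermediate
17 | (3R,3aS,4S,8aS)-3-hydroxy-6,8a-dimethyl-8-oxo-3-(propan-2-yl)-1,2,3,3a,4,5,8,8a-octahydroazulen-4-yl 3,4-dimethoxybenzoate | COc1ccc(C(=O)O[C@H]2CC(C)=CC(=O)[C@@]3(C)CC[C@@](O)(C(C)C)[C@H]23)cc1OC | target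

**Step count**
Total: 9 steps. Longest linear sequence: 8 steps (3 → 6 → 7 → 10 → 12 → 13 → 14 → 16 → 17).

**Steps most likely to fail**

Step 5 (ring expansion that sets the quaternary centre). The risks are:
- low enantioselectivity, because the methyl group and the CH2 of the side chain at the radical centre are similar in size, and the adjacent carbinol carbon is racemic;
- fluorination of the enol ether by the oxidant;
- ionisation of the vinylogous hemiketal.

Fallback, setting out from 1 and coming back at 12: 1 is condensed with menthol of the appropriate hand (p-TsOH, toluene, Dean–Stark) and the (5R)-epimer of the menthyl vinylogous ester F1 is secured by crystallisation. Addition of 8 gives the carbinol F2. Ring expansion under the step 5 conditions, but with achiral N,N′-bis(3,5-di-tert-butylsalicylidene)ethane-1,2-diaminocobalt (C32H46CoN2O2, divalent cobalt) and a neutral work-up, gives the C2-epimeric menthyl enol ethers, the (2S,6R)-isomer F3 and the (2R,6R)-isomer F4. These are now diastereomers and are separated. 1 M HCl on F3 gives 12 as its single (2S,6R)-isomer. The stereochemistry then comes from a chiral auxiliary and a separation, not from the catalyst.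

Step 6 (aldol). The risks are:
- the kinetic closure onto the ring enolate is expected to be cis-fused, so the outcome rests on equilibration;
- the trans over cis preference may be small;
- bridged ketols or dehydration may compete.

Step 9 (late dehydrogenation). The risks are:
- vinylogous loss of the veratrate through the dienol;
- over-oxidation to the dienone.

Fallback, setting out from 14 and coming back at 17: the enone is made before the ester is present. TMSOTf/Et3N (CH2Cl2, 0 °C) converts 14 into the silyl enol ether bis(silyl ether) F5. Pd(OAc)2 in MeCN (Saegusa–Ito) gives the bis(silyl) enone F6. K2CO3/MeOH gives the enone diol F7. Acylation with 15 (Et3N, DMAP, CH2Cl2) gives 17.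

**Further compounds**
F1 | step 5 | (5R)-5-methyl-3-{[5-methyl-2-(propan-2-yl)cyclohexyl]oxy}cyclohex-2-en-1-one (the SMILES of F1–F4 omit the stereocentres of the menthyl group, which is of one hand) | C[C@H]1CC(=O)C=C(OC2CC(C)CCC2C(C)C)C1
F2 | step 5 | (5S)-5-methyl-3-{[5-methyl-2-(propan-2-yl)cyclohexyl]oxy}-1-{4-[2-(propan-2-yl)-1,3-dioxolan-2-yl]but-1-en-2-yl}cyclohex-2-en-1-ol (both carbinol epimers) | C[C@H]1CC(O)(C(=C)CCC2(C(C)C)OCCO2)C=C(OC3CC(C)CCC3C(C)C)C1
F3 | step 5 | (2S,6R)-2,6-dimethyl-4-{[5-methyl-2-(propan-2-yl)cyclohexyl]oxy}-2-{2-[2-(propan-2-yl)-1,3-dioxolan-2-yl]ethyl}cyclohept-3-en-1-one | O=C1C[C@H](C)CC(OC3CC(C)CCC3C(C)C)=C[C@]1(C)CCC2(C(C)C)OCCO2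
F4 | step 5 | (2R,6R)-2,6-dimethyl-4-{[5-methyl-2-(propan-2-yl)cyclohexyl]oxy}-2-{2-[2-(propan-2-yl)-1,3-dioxolan-2-yl]ethyl}cyclohept-3-en-1-one | O=C1C[C@H](C)CC(OC3CC(C)CCC3C(C)C)=C[C@@]1(C)CCC2(C(C)C)OCCO2
F5 | step 9 | 3,4-bis(trimethylsilyl) ether 8-trimethylsilyl enol ether of 14 | C[Si](C)(C)O[C@H]1CC(C)C=C(O[Si](C)(C)C)[C@@]2(C)CC[C@@](O[Si](C)(C)C)(C(C)C)[C@H]12
F6 | step 9 | (3R,3aS,4S,8aS)-6,8a-dimethyl-3-(propan-2-yl)-3,4-bis(trimethylsilyloxy)-2,3,3a,4,5,8a-hexahydroazulen-8(1H)-one | C[Si](C)(C)O[C@H]1CC(C)=CC(=O)[C@@]2(C)CC[C@@](O[Si](C)(C)C)(C(C)C)[C@H]12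
F7 | step 9 | (3R,3aS,4S,8aS)-3,4-dihydroxy-6,8a-dimethyl-3-(propan-2-yl)-2,3,3a,4,5,8a-hexahydroazulen-8(1H)-one | O[C@H]1CC(C)=CC(=O)[C@@]2(C)CC[C@@](O)(C(C)C)[C@H]12
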